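Remark on the chemistry: isopoegin B has no stereocentre. Enol 11 is written as its hydrogen-bonded Z form, which exchanges freely with its other tautomers, so the route has only regiochemical tasks.

## Structural features

Isopoegin B is an isoflavone: a benzene ring (ring A) fused through the C4a–C8a bond to a 4-pyranone (ring C), with a second benzene ring (ring B) attached to C3 by the C3–C1' bond. Ring A carries a hydroxyl on C5, hydrogen-bonded to the C4 carbonyl, and a methyl ether on C7. Ring B is a resorcinol with hydroxyls on C2' and C4' and a 3-methylbut-2-enyl (prenyl) chain on C5', next to the 4'-hydroxyl. There is no stereocentre, so no stereocentres stand next to each other, and the prenyl double bond ends in two methyl groups and has no geometry. The fragile parts are the prenyl olefin beside a free phenol (acid can close a dimethylchroman ring or add across the double bond), the C2=C3–C4=O enone of ring C (hard nucleophiles add at C2 and can open the pyranone with loss of C2), and the electron-rich phenols (oxidation). The real difficulty is regiochemical: the 5- and 7-oxygens of ring A must be told apart, the prenyl group must end up on C5' alone, and the two arenes must be joined through the C2–C3–C4 unit. The key step exploits the fact that C8a (bearing O1) and C5 (bearing the hydroxyl) are the two ortho neighbours of C4a, while C7 (bearing the methoxy group) is para to it. An aroyl group with fluorine on both ortho carbons and methoxy on the para carbon is therefore symmetric about the C4–C4a–C7 axis: either fluorine can be displaced by the enolate oxygen to make O1–C8a, and the fluorine left over sits on C5, still activated by the C4 carbonyl for exchange to hydroxyl.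

## Logic of the disconnections

15 back to 14. The two O–CH2 acetal bonds on O2' and O4' are cut last. The ring B phenols must stay masked through enolate, hydride-base and SNAr steps, and the mask must come off without hydrogenolysis (prenyl olefin) and without strong Lewis acid (7-methyl ether). The gain is that no compound before 15 has an acidic ring B hydroxyl. The demand on the forward step is an acid dilute enough to leave the prenyl olefin and the neighbouring 4'-hydroxyl alone.

14 back to 12, through 13. The C5–O bond is exchanged for a C5–F bond. Fluorine on C5 is ortho to the carbon that carries the C4 carbonyl and meta to both ring oxygens, so it is the one position of 12 activated for substitution. The gain is large: the 5-hydroxyl/7-methoxy differentiation disappears, because the precursor ring becomes symmetric. The demand is an oxygen nucleophile that attacks C5 in preference to C2 and that unmasks to the phenoxide under the same basic conditions, which is what the β-elimination of 13 provides.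

12 back to 11. The O1–C8a bond is cut, which opens ring C to an acyclic 2-aryl-3-hydroxypropenone. Both C–O bonds of ring A that flank C4a are now traced to two equivalent C–F bonds, so the forward closure has no regiochemical choice. The demand is a base strong enough to form the enolate but too weak and too dry to cleave the formyl group or touch the second fluorine. For that reason 11 is isolated and cyclised separately rather than in the formylation mixture, where ethoxide is present.

11 back to 10. The C2–C3 bond is cut, removing C2 as a formyl group. The only enolisable position of 10 is the CH2 between the ketone and ring B, so a crossed Claisen formylation can go nowhere else. The demand is low temperature, so that ethoxide does not attack the C–F bonds.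

10 back to 9, and 9 back to 6 and 8. The C3–C4 bond is cut after an ester group is added to C3 as a temporary activator. The gain is a convergent union of a ring B arylacetate (6) with a ring A aroyl chloride (8, one step from 7). The demands are C- rather than O-acylation, met by a preformed lithium ester enolate, and removal of the ester under neutral conditions so that acetals and C–F bonds survive.

6 back to 4 and 5. The C5'–CH2 bond of the prenyl chain is cut to an aryl bromide and an allylic stannane. The gain is that the position of the prenyl group is fixed by the position of the bromine. The demand is that the coupling delivers the linear and not the branched allyl isomer.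

4 back to 3, 2 and 1. The C5'–Br bond, the two acetal O–C bonds and the ester O–CH3 bond are cut in turn. The acetals are put on before the bromine, because in 3 the carbon para to one acetal oxygen and ortho to the other is the only activated, unhindered ring position, whereas the free resorcinol would brominate less cleanly. The demand is mono-bromination without radical attack on the benzylic CH2.

## Other disconnections considered

Alternative 1: The cut is at C3–C1' and at O1–C2. Ring B is traced back to the β-carbon of a 2'-hydroxychalcone, A1 [(E)-3-[5-bromo-2,4-bis(methoxymethoxy)phenyl]-1-[2-hydroxy-4-methoxy-6-(methoxymethoxy)phenyl]prop-2-en-1-one], which would come from an aldol condensation of an acetophenone half with a benzaldehyde half.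
- Forward key step: PhI(OAc)2 (trivalent iodine) and acid in methanol with trimethyl orthoformate would bind the enol form of A1 at the α-carbon, methanol would add at the β-carbon, and loss of the reduced iodine reagent would draw ring B from the β- to the α-carbon while the old β-carbon becomes an acetal. HCl added to the same flask would then remove the protecting acetals and close ring C to give A2 [3-(5-bromo-2,4-dihydroxyphenyl)-5-hydroxy-7-methoxychromen-4-one]. A Stille prenylation of A2 would complete 15.
- In its favour: it follows the biosynthetic logic, the migrating ring is electron-rich and should migrate readily, all ring A oxygens are present from the start, and the prenyl group arrives after the last acid treatment.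
- Against it here: both arenes of A1 are activated enough to be oxidised or iodinated by the reagent, and the free 2'-hydroxyl offers competing oxidative closures to flavone- or aurone-type skeletons. The final coupling would have to run on A2, a triphenol whose bromine lies ortho to a free hydroxyl, with the same linear-versus-branched question as step 4 and no later step in which to repair it.
- Comparison: On structure, the plans differ in how the 5-oxygen is secured (present in A1, latent as fluorine in 11 and 12). On mechanism, the alternative rests on an oxidative cationic 1,2-shift whose chemoselectivity must be won, whereas the chosen plan uses polar closed-shell steps in which symmetry removes the choice. On step economy the alternative is the better of the two: it should need clearly fewer steps and it spares the prenylated phenol any acid.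

Alternative 2: Ring B itself is dissected by cutting C1'–C2', C2'–C3', C4'–C5' and C5'–C6'. The pieces are an α-diazo enone attached to C3 of a complete chromone, A3 [5-(tert-butyldimethylsilyloxy)-3-[(1E)-4-diazo-7-methyl-3-oxoocta-1,6-dienyl]-7-methoxychromen-4-one], and a siloxyalkyne, A4 [ethynyloxy(triisopropyl)silane].
- Forward key step (a vinylketene benzannulation): irradiation of A3 would trigger a Wolff shift, and the ketene so formed would add A4 in a [2+2] sense. Warming would bring about a four-electron ring opening, a six-electron electrocyclisation and tautomerisation to the phenol A5 [5-(tert-butyldimethylsilyloxy)-3-[2-hydroxy-5-(3-methylbut-2-enyl)-4-(triisopropylsilyloxy)phenyl]-7-methoxychromen-4-one]. Fluoride would then remove both silyl groups to give 15.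
- In its favour: the positions of all four ring B substituents follow from the mechanism, the prenyl chain is carried in on the diazo carbon so that no cross-coupling and no electrophilic substitution is needed, and the end game uses fluoride instead of acid.
- Against it here: ring B is the part that can be bought almost complete, so the effort goes into the wrong ring, and the chromone of A3 must still be built by some other ring C synthesis. A carbene with a CH2 group beside it can undergo a 1,2-hydride shift instead of the Wolff shift, the prenyl olefin lies within reach for cyclopropanation, the chromone is itself a chromophore, and the terminal siloxyalkyne A4 is delicate.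
- Comparison: On structure, the alternative is the better plan for the prenyl regiochemistry and for the acid-free deprotection, and it equals the chosen plan in having no regiochemical choice in its key step. On mechanism, it strings several pericyclic events after a photochemical carbene step, each with a competing channel in this substrate, against a single addition–elimination in the chosen plan. On step economy it is the poorer, because A3 needs a long linear preparation before the key step.

Alternative 3: The cuts are C3–C4 and O1–C2. Ring C would be assembled from a salicylate-type acyl donor, the benzodioxinone A6 [7-methoxy-5-(methoxymethoxy)-2,2-dimethyl-1,3-benzodioxin-4-one], and a two-carbon nucleophile, the cyclohexylimine A7 [(E)-N-cyclohexyl-2-[2,4-bis(methoxymethoxy)-5-(3-methylbut-2-enyl)phenyl]ethanimine].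
- Forward key step: the lithium aza-enolate of A7 (LiN(iPr)2) would add to the lactone-type carbonyl of A6, the ketal carbon would leave as its ketone and free the phenoxide, and on acidification that phenol would add to the imine carbon and expel the amine. This would give A8 [3-[2,4-bis(methoxymethoxy)-5-(3-methylbut-2-enyl)phenyl]-7-methoxy-5-(methoxymethoxy)chromen-4-one], and one acid treatment of A8 would give 15.
- In its favour: it is convergent, makes two bonds of ring C in one operation, needs no fluorine-for-oxygen exchange, and shares the ring B chemistry of steps 1 to 4, A7 being two steps from 6.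
- Against it here: an arylacetaldehyde derivative such as A7 enolises, self-condenses and oxidises easily. The acylation product is more acidic than A7 and would consume a second equivalent of aza-enolate or base. The carbonyl of A6 is flanked by two ortho oxygens and is hindered and deactivated. A6 also requires the two phenols of a 2,4,6-trioxygenated benzoic acid to be told apart before the key step.
- Comparison: On structure, it is the better plan in carrying the 5-oxygen as an acetal, which makes the end game one step shorter. On mechanism, both plans close ring C by polar addition–elimination, and the chosen plan has the more robust nucleophile (a stabilised formyl-ketone enolate against an aza-enolate of an aldehyde imine) and no proton-transfer drain. On step economy the two are about equal overall, and the alternative has the shorter longest linear sequence.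

Key step: step 9

## Steps

Step 1
Reactants: 1 2,4-dihydroxyphenylacetic acid
Product: 2 methyl 2-(2,4-dihydroxyphenyl)acetate
Conditions: MeOH, cat. H2SO4, reflux
Reagents that add atoms: methanol (CO)
Why: Fischer esterification; the large excess of methanol drives the equilibrium and also opens any benzofuranone formed from the ortho-hydroxy acid, and the phenols do not react.

Step 2
Reactants: 2 methyl 2-(2,4-dihydroxyphenyl)acetate
Product: 3 methyl 2-[2,4-bis(methoxymethoxy)phenyl]acetate
Conditions: MOMCl, iPr2NEt, CH2Cl2, 0 °C → rt
Reagents that add atoms: chloromethyl methyl ether (COCCl)
Why: O-alkylation of both phenols by the reactive α-chloro ether (Williamson-type acetal formation) under an amine base that does not enolise the ester. The acetals withstand every later basic and organometallic step and, put on before the bromination, leave a single activated and unhindered ring position.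

Step 3
Reactants: 3 methyl 2-[2,4-bis(methoxymethoxy)phenyl]acetate
Product: 4 methyl 2-[5-bromo-2,4-bis(methoxymethoxy)phenyl]acetate
Conditions: NBS, MeCN, 0 °C → rt, dark
Reagents that add atoms: N-bromosuccinimide (O=C1CCC(=O)N1Br)
Why: Electrophilic aromatic bromination; C5 is para to the 2-alkoxy and ortho to the 4-alkoxy group, whereas C3 is flanked by two substituents and C6 is meta to both, so mono-bromination at C5 should result. Polar solvent and darkness suppress radical bromination of the benzylic CH2.

Step 4
Reactants: 4 methyl 2-[5-bromo-2,4-bis(methoxymethoxy)phenyl]acetate; 5 tributyl(3-methylbut-2-enyl)stannane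
Product: 6 methyl 2-[2,4-bis(methoxymethoxy)-5-(3-methylbut-2-enyl)phenyl]acetate
Conditions: Pd(PPh3)4 (cat.), DMF, 100 °C
Reagents that add atoms: none
Why: Stille coupling; zerovalent palladium inserts into the C–Br bond, the allylic stannane transmetalates, and reductive elimination at the less hindered primary terminus of the allyl ligand should give the linear prenyl arene. The neutral conditions leave the ester and the acetals untouched.

Step 5
Reactants: 7 2,6-difluoro-4-methoxybenzoic acid
Product: 8 2,6-difluoro-4-methoxybenzoyl chloride
Conditions: (COCl)2, cat. DMF, CH2Cl2, 0 °C → rt; evaporate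
Reagents that add atoms: oxalyl chloride (O=C(Cl)C(=O)Cl)
Why: Acid chloride formation through the chloroiminium species made from DMF; the by-products are gases, so the crude chloride can be used directly.

Step 6
Reactants: 6 methyl 2-[2,4-bis(methoxymethoxy)-5-(3-methylbut-2-enyl)phenyl]acetate; 8 2,6-difluoro-4-methoxybenzoyl chloride
Product: 9 methyl 2-[2,4-bis(methoxymethoxy)-5-(3-methylbut-2-enyl)phenyl]-3-(2,6-difluoro-4-methoxyphenyl)-3-oxopropanoate (racemic)
Conditions: LiN(SiMe3)2 (2.2 equiv), THF, −78 °C; then 8, −78 → −20 °C; AcOH
Reagents that add atoms: none
Why: Crossed Claisen C-acylation of a preformed lithium ester enolate by a non-enolisable aroyl chloride; the second equivalent of base converts the β-keto ester into its enolate as it forms, which stops further acylation, and the low temperature keeps the C–F bonds out of play. The stereocentre at C2 is formed racemic and is removed in step 7.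

Step 7
Reactants: 9 methyl 2-[2,4-bis(methoxymethoxy)-5-(3-methylbut-2-enyl)phenyl]-3-(2,6-difluoro-4-methoxyphenyl)-3-oxopropanoate
Product: 10 2-[2,4-bis(methoxymethoxy)-5-(3-methylbut-2-enyl)phenyl]-1-(2,6-difluoro-4-methoxyphenyl)ethanone
Conditions: LiCl, H2O, DMSO, 120–130 °C
Reagents that add atoms: none
Why: Krapcho dealkoxycarbonylation; chloride removes the ester methyl group by SN2 and carbon dioxide is lost from the activated α-aryl β-keto acid unit. The medium is essentially neutral, so acetals, olefin and C–F bonds should survive.

Step 8
Reactants: 10 2-[2,4-bis(methoxymethoxy)-5-(3-methylbut-2-enyl)phenyl]-1-(2,6-difluoro-4-methoxyphenyl)ethanone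
Product: 11 (Z)-2-[2,4-bis(methoxymethoxy)-5-(3-methylbut-2-enyl)phenyl]-1-(2,6-difluoro-4-methoxyphenyl)-3-hydroxyprop-2-en-1-one
Conditions: NaH, HCO2Et, THF (cat. EtOH), 0 °C → rt; AcOH, 0 °C
Reagents that add atoms: ethyl formate (CCOC=O)
Why: Crossed Claisen formylation at the only enolisable carbon; the product is held as its stabilised enolate, which drives the equilibrium, and cold acidification releases the chelated Z enol, whose geometry is set by the hydrogen bond to the ketone. While the ketone is present as its enolate the aroyl ring is deactivated, which together with the low temperature keeps ethoxide from displacing fluoride.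

Step 9
Reactants: 11 (Z)-2-[2,4-bis(methoxymethoxy)-5-(3-methylbut-2-enyl)phenyl]-1-(2,6-difluoro-4-methoxyphenyl)-3-hydroxyprop-2-en-1-one
Product: 12 3-[2,4-bis(methoxymethoxy)-5-(3-methylbut-2-enyl)phenyl]-5-fluoro-7-methoxychromen-4-one
Conditions: K2CO3, dry DMF, rt → 60 °C
Reagents that add atoms: none
Why: K2CO3 deprotonates the acidic enol of 11 to the delocalised enolate of the formyl ketone, and its oxygen, which can sit cis to the aroyl group, adds to one fluorine-bearing carbon ortho to the carbonyl to give a Meisenheimer adduct whose charge is taken up through C4a by the C4 carbonyl; loss of fluoride then forms the O1–C8a bond. The closest known reaction type is the base-mediated cyclisation of enolates of 1-(2-fluoroaryl) 1,3-dicarbonyl compounds to chromones and flavones, the oxygen counterpart of the quinolone-forming SNAr ring closure. Ring C closes in a six-membered mode on a trigonal aromatic carbon (formally 6-exo-trig if the C8a=C8 bond is taken as the one attacked; for an addition–elimination on an arene the label is only formal). No stereocentre is formed. Three selectivities are needed: oxygen against carbon attack is settled by ring size, since C3 could reach the arene only through a four-membered ring; the choice between the two fluorines does not arise, because rotation about the C4–C4a bond exchanges them and either closure gives 12; and single against double substitution is settled because the fluorine left on C5 has no internal nucleophile and carbonate is too weak an external one. Dry DMF at moderate temperature avoids retro-Claisen loss of the formyl carbon and leaves the acetals and the prenyl group untouched.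

Step 10
Reactants: 12 3-[2,4-bis(methoxymethoxy)-5-(3-methylbut-2-enyl)phenyl]-5-fluoro-7-methoxychromen-4-one
Product: 14 3-[2,4-bis(methoxymethoxy)-5-(3-methylbut-2-enyl)phenyl]-5-hydroxy-7-methoxychromen-4-one, via 5-[2-(methylsulfonyl)ethoxy] ether 13 (not isolated)
Conditions: MeSO2CH2CH2OH, NaH, DMF, 0 °C → rt; AcOH
Reagents that add atoms: 2-(methylsulfonyl)ethanol (CS(=O)(=O)CCO)
Why: SNAr followed by E1cB elimination; the sodium alkoxide displaces the C5 fluoride, which is ortho to the carbon bearing the C4 carbonyl and meta to both ring oxygens, and ether 13 then loses methyl vinyl sulfone under the excess base to give the phenoxide, stabilised by chelation to C4=O. A hydroxide surrogate is used because hydroxide itself would add at C2 and open the pyranone, whereas addition of an alkoxide at C2 under dry conditions is reversible.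

Step 11
Reactants: 14 3-[2,4-bis(methoxymethoxy)-5-(3-methylbut-2-enyl)phenyl]-5-hydroxy-7-methoxychromen-4-one
Product: 15 isopoegin B, 3-[2,4-dihydroxy-5-(3-methylbut-2-enyl)phenyl]-5-hydroxy-7-methoxychromen-4-one
Conditions: 3 M aq. HCl, MeOH, 40 °C
Reagents that add atoms: none
Why: Acid-catalysed solvolysis of the two aryl acetals (transacetalisation to dimethoxymethane). Dilute acid and mild warming are chosen so that the prenyl olefin is not protonated and the 4'-hydroxyl does not add to it; the methyl ether and the chelated 5-hydroxyl are inert.

## Compound list

1 | 2,4-dihydroxyphenylacetic acid | OC(=O)Cc1ccc(O)cc1O | starting material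
2 | methyl 2-(2,4-dihydroxyphenyl)acetate | COC(=O)Cc1ccc(O)cc1O | intermediate
3 | methyl 2-[2,4-bis(methoxymethoxy)phenyl]acetate | COCOc1ccc(CC(=O)OC)c(OCOC)c1 | intermediate
4 | methyl 2-[5-bromo-2,4-bis(methoxymethoxy)phenyl]acetate | COCOc1cc(OCOC)c(CC(=O)OC)cc1Br | intermediate
5 | tributyl(3-methylbut-2-enyl)stannane | CCCC[Sn](CCCC)(CCCC)CC=C(C)C | starting material
6 | methyl 2-[2,4-bis(methoxymethoxy)-5-(3-methylbut-2-enyl)phenyl]acetate | COCOc1cc(OCOC)c(CC(=O)OC)cc1CC=C(C)C | intermediate
7 | 2,6-difluoro-4-methoxybenzoic acid | COc1cc(F)c(C(=O)O)c(F)c1 | starting material
8 | 2,6-difluoro-4-methoxybenzoyl chloride | COc1cc(F)c(C(=O)Cl)c(F)c1 | intermediate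
9 | methyl 2-[2,4-bis(methoxymethoxy)-5-(3-methylbut-2-enyl)phenyl]-3-(2,6-difluoro-4-methoxyphenyl)-3-oxopropanoate (racemic, configurationally labile) | COC(=O)C(C(=O)c1c(F)cc(OC)cc1F)c1cc(CC=C(C)C)c(OCOC)cc1OCOC | intermediate
10 | 2-[2,4-bis(methoxymethoxy)-5-(3-methylbut-2-enyl)phenyl]-1-(2,6-difluoro-4-methoxyphenyl)ethanone | O=C(Cc1cc(CC=C(C)C)c(OCOC)cc1OCOC)c1c(F)cc(OC)cc1F | intermediate
11 | (Z)-2-[2,4-bis(methoxymethoxy)-5-(3-methylbut-2-enyl)phenyl]-1-(2,6-difluoro-4-methoxyphenyl)-3-hydroxyprop-2-en-1-one | O/C=C(\C(=O)c1c(F)cc(OC)cc1F)c1cc(CC=C(C)C)c(OCOC)cc1OCOC | intermediate
12 | 3-[2,4-bis(methoxymethoxy)-5-(3-methylbut-2-enyl)phenyl]-5-fluoro-7-methoxychromen-4-one | COc1cc(F)c2c(=O)c(-c3cc(CC=C(C)C)c(OCOC)cc3OCOC)coc2c1 | intermediate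
13 | 3-[2,4-bis(methoxymethoxy)-5-(3-methylbut-2-enyl)phenyl]-7-methoxy-5-[2-(methylsulfonyl)ethoxy]chromen-4-one (not isolated) | COc1cc(OCCS(C)(=O)=O)c2c(=O)c(-c3cc(CC=C(C)C)c(OCOC)cc3OCOC)coc2c1 | intermediate
14 | 3-[2,4-bis(methoxymethoxy)-5-(3-methylbut-2-enyl)phenyl]-5-hydroxy-7-methoxychromen-4-one | COc1cc(O)c2c(=O)c(-c3cc(CC=C(C)C)c(OCOC)cc3OCOC)coc2c1 | intermediate
15 | isopoegin B, 3-[2,4-dihydroxy-5-(3-methylbut-2-enyl)phenyl]-5-hydroxy-7-methoxychromen-4-one | COc1cc(O)c2c(=O)c(-c3cc(CC=C(C)C)c(O)cc3O)coc2c1 | target

## Step count and least certain steps

Total step count: 11. Longest linear sequence: 10 steps (steps 1 to 4 and 6 to 11, from 1 to 15); step 5 is a one-step branch that prepares 8.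

Step 9 (key step). The most likely failure is loss of the formyl carbon by retro-Claisen cleavage before ring closure, if traces of water or hydroxide are present. If the closure has to be forced, amine released from warm DMF could also attack the activated C5–F bond. The para methoxy group makes the arene only moderately electrophilic, which is why forcing might be needed. The fallback closes ring C through O1–C2 instead of O1–C8a and sets out from 10. Acetohydroxamic acid and K2CO3 in DMSO at about 80 °C should exchange one of the two equivalent fluorines for oxygen; the hydroxamic acid is more acidic than the ketone, so the ketone stays largely un-enolised and activating. The exchange passes through N-[2-[2-[2,4-bis(methoxymethoxy)-5-(3-methylbut-2-enyl)phenyl]acetyl]-3-fluoro-5-methoxyphenoxy]acetamide F1, which fragments in the flask by a Lossen-type rearrangement to the phenoxide. The phenoxide deactivates the ring against a second exchange, and acidification should give 2-[2,4-bis(methoxymethoxy)-5-(3-methylbut-2-enyl)phenyl]-1-(2-fluoro-6-hydroxy-4-methoxyphenyl)ethanone F2. Heating F2 with N,N-dimethylformamide dimethyl acetal in toluene should give the enaminone (E)-2-[2,4-bis(methoxymethoxy)-5-(3-methylbut-2-enyl)phenyl]-3-(dimethylamino)-1-(2-fluoro-6-hydroxy-4-methoxyphenyl)prop-2-en-1-one F3. Its phenol adds to the aminomethylene carbon and expels dimethylamine, which is the classical deoxybenzoin closure, and the route is rejoined at 12.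

Step 4. The most likely failure is allylic transposition during transmetalation or reductive elimination, leading to the branched 1,1-dimethylallyl isomer. Slow oxidative addition into the electron-rich, ortho-alkoxy C–Br bond, with protodestannylation taking over, is a second risk. The fallback sets out from 4. Stille coupling with allyltributylstannane (Pd(PPh3)4, DMF), whose allyl group has two identical termini, should give methyl 2-[2,4-bis(methoxymethoxy)-5-(prop-2-enyl)phenyl]acetate F4. Cross-metathesis of F4 with an excess of 2-methylbut-2-ene and the second-generation Grubbs catalyst in CH2Cl2 then exchanges the CH2 terminus for CMe2, and the route is rejoined at 6.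

Step 7. The most likely failure is attack of the carboxylate or enol oxygen on an ortho C–F bond at the temperature needed for demethylation (closure to a coumarin- or chromone-type ring), or displacement of fluoride by water. The fallback uses no β-keto ester and no heating; it sets out from 6 and would also cover a failure of step 6. LiOH in aqueous THF should give 2-[2,4-bis(methoxymethoxy)-5-(3-methylbut-2-enyl)phenyl]acetic acid F5. Its enediolate (LiN(iPr)2, 2 equiv, THF, −78 → 0 °C) is used in excess over 8, because the acylation product is deprotonated by it. C-acylation by 8 at −78 °C should give the lithium salt of 2-[2,4-bis(methoxymethoxy)-5-(3-methylbut-2-enyl)phenyl]-3-(2,6-difluoro-4-methoxyphenyl)-3-oxopropanoic acid F6, which should lose carbon dioxide when the mixture is brought to about pH 4 and warmed gently. The route is rejoined at 10, bypassing 9, and surplus F5 is recovered by base extraction.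

Step 10. The most likely failure is conjugate addition of the alkoxide at C2 followed by opening of the pyranone and loss of C2, in competition with substitution at C5; a strong base with a hard alkoxide favours this if any water is present. The fallback replaces the alkoxide and β-elimination by an α-effect oxygen nucleophile under carbonate and sets out from 12. Acetohydroxamic acid and K2CO3 in DMSO at 70–80 °C should give N-[[3-[2,4-bis(methoxymethoxy)-5-(3-methylbut-2-enyl)phenyl]-7-methoxy-4-oxochromen-5-yl]oxy]acetamide F7, which fragments in the flask to the chelated phenoxide. The route is rejoined at 14, bypassing 13.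

Step 11. The most likely failure is protonation of the prenyl olefin, followed by ring closure of the 4'-hydroxyl onto the tertiary cation (dimethylchroman formation) or by addition of methanol or HCl. The fallback avoids free protic acid and sets out from 14. Me3SiOTf with 2,2'-bipyridyl in CH2Cl2 at 0 °C should convert the aryl acetals into aryl silyl ethers and silylate the 5-hydroxyl as well, giving 7-methoxy-3-[5-(3-methylbut-2-enyl)-2,4-bis(trimethylsilyloxy)phenyl]-5-(trimethylsilyloxy)chromen-4-one F8. Water at neutral pH then hydrolyses F8, and the route is rejoined at 15.

## Further compounds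

F1 | step 9 | N-[2-[2-[2,4-bis(methoxymethoxy)-5-(3-methylbut-2-enyl)phenyl]acetyl]-3-fluoro-5-methoxyphenoxy]acetamide | CC(=O)NOc1cc(OC)cc(F)c1C(=O)Cc1cc(CC=C(C)C)c(OCOC)cc1OCOC
F2 | step 9 | 2-[2,4-bis(methoxymethoxy)-5-(3-methylbut-2-enyl)phenyl]-1-(2-fluoro-6-hydroxy-4-methoxyphenyl)ethanone | COc1cc(O)c(C(=O)Cc2cc(CC=C(C)C)c(OCOC)cc2OCOC)c(F)c1
F3 | step 9 | (E)-2-[2,4-bis(methoxymethoxy)-5-(3-methylbut-2-enyl)phenyl]-3-(dimethylamino)-1-(2-fluoro-6-hydroxy-4-methoxyphenyl)prop-2-en-1-one | CN(C)/C=C(/C(=O)c1c(O)cc(OC)cc1F)c1cc(CC=C(C)C)c(OCOC)cc1OCOC
F4 | step 4 | methyl 2-[2,4-bis(methoxymethoxy)-5-(prop-2-enyl)phenyl]acetate | COCOc1cc(OCOC)c(CC(=O)OC)cc1CC=C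
F5 | step 7 | 2-[2,4-bis(methoxymethoxy)-5-(3-methylbut-2-enyl)phenyl]acetic acid | COCOc1cc(OCOC)c(CC(=O)O)cc1CC=C(C)C
F6 | step 7 | 2-[2,4-bis(methoxymethoxy)-5-(3-methylbut-2-enyl)phenyl]-3-(2,6-difluoro-4-methoxyphenyl)-3-oxopropanoic acid (racemic) | OC(=O)C(C(=O)c1c(F)cc(OC)cc1F)c1cc(CC=C(C)C)c(OCOC)cc1OCOC
F7 | step 10 | N-[[3-[2,4-bis(methoxymethoxy)-5-(3-methylbut-2-enyl)phenyl]-7-methoxy-4-oxochromen-5-yl]oxy]acetamide | CC(=O)NOc1cc(OC)cc2occ(-c3cc(CC=C(C)C)c(OCOC)cc3OCOC)c(=O)c12
F8 | step 11 | 7-methoxy-3-[5-(3-methylbut-2-enyl)-2,4-bis(trimethylsilyloxy)phenyl]-5-(trimethylsilyloxy)chromen-4-one | COc1cc(O[Si](C)(C)C)c2c(=O)c(-c3cc(CC=C(C)C)c(O[Si](C)(C)C)cc3O[Si](C)(C)C)coc2c1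
A1 | alternative 1 | (E)-3-[5-bromo-2,4-bis(methoxymethoxy)phenyl]-1-[2-hydroxy-4-methoxy-6-(methoxymethoxy)phenyl]prop-2-en-1-one | COCOc1cc(OCOC)c(/C=C/C(=O)c2c(O)cc(OC)cc2OCOC)cc1Br
A2 | alternative 1 | 3-(5-bromo-2,4-dihydroxyphenyl)-5-hydroxy-7-methoxychromen-4-one | COc1cc(O)c2c(=O)c(-c3cc(Br)c(O)cc3O)coc2c1
A3 | alternative 2 | 5-(tert-butyldimethylsilyloxy)-3-[(1E)-4-diazo-7-methyl-3-oxoocta-1,6-dienyl]-7-methoxychromen-4-one | COc1cc(O[Si](C)(C)C(C)(C)C)c2c(=O)c(/C=C/C(=O)C(=[N+]=[N-])CC=C(C)C)coc2c1
A4 | alternative 2 | ethynyloxy(triisopropyl)silane | C#CO[Si](C(C)C)(C(C)C)C(C)C
A5 | alternative 2 | 5-(tert-butyldimethylsilyloxy)-3-[2-hydroxy-5-(3-methylbut-2-enyl)-4-(triisopropylsilyloxy)phenyl]-7-methoxychromen-4-one | COc1cc(O[Si](C)(C)C(C)(C)C)c2c(=O)c(-c3cc(CC=C(C)C)c(O[Si](C(C)C)(C(C)C)C(C)C)cc3O)coc2c1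
A6 | alternative 3 | 7-methoxy-5-(methoxymethoxy)-2,2-dimethyl-1,3-benzodioxin-4-one | COCOc1cc(OC)cc2OC(C)(C)OC(=O)c12
A7 | alternative 3 | (E)-N-cyclohexyl-2-[2,4-bis(methoxymethoxy)-5-(3-methylbut-2-enyl)phenyl]ethanimine | COCOc1cc(OCOC)c(C/C=N/C2CCCCC2)cc1CC=C(C)C
A8 | alternative 3 | 3-[2,4-bis(methoxymethoxy)-5-(3-methylbut-2-enyl)phenyl]-7-methoxy-5-(methoxymethoxy)chromen-4-one | COc1cc(OCOC)c2c(=O)c(-c3cc(CC=C(C)C)c(OCOC)cc3OCOC)coc2c1
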